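Everything rests on cutting ring C, the outer benzo ring of the dibenzofuran. Numbered C1 (furan C–O carbon), C2 (aryloxy), C3 (OH), C4 (H), C5 (OH), C6 (bonded to ring B), it is a hydroquinone whose para oxygens C2 and C5 flank the furan-fused pair C1/C6. A Dötz benzannulation of a benzofuran-3-yl(methoxy)carbene complex of zerovalent chromium with ethoxyacetylene makes C5–C4, C3–C2 and C2–C1 (C2 from CO) at once and delivers C5–OMe, C3–OEt and the only free phenol, C2–OH, for the ring F ether. The carbene carries ring B with its two dioxin oxygens protected differently (benzyl, MOM), so ring A is later fused in one orientation.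

Key step: step 9

Remark (labels): ring B (central): B4 furan C–O carbon, B5 bonded to C6, B6 and B1 the dioxin carbons (B6 next to B5), B2 (OH), B3 (H). Ring A carbons are written with a prime to keep them apart from those of ring C: C5′ and C6′ are joined through oxygen to B6 and B1; C1′ (aryloxy), C2′ (OH), C3′ (H), C4′ (OH). Rings E and F are the 3,5-dihydroxyphenyl groups on the C1′ and C2 oxygens.

Remark (stereochemistry): the target has no stereocentre, so no step sets or has to keep configuration.

Assumption: compounds 1, 3, 12, 16 (as its hexane solution), 19 and 22 and all reagents are bought.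

**Route**

Step 1
Reactants: 1 2-hydroxy-4,6-dimethoxybenzaldehyde
Product: 2 2,6-dihydroxy-4-methoxybenzaldehyde
Conditions: AlCl3 (3 equiv), PhCl, 80 °C; aq. HCl
Reagents that add atoms: none
Why: Chelation-controlled Lewis-acid ether cleavage, in which aluminium held between the carbonyl oxygen and the ortho oxygen removes only the methyl group ortho to the aldehyde and should leave the para methoxy group, gives an aldehyde whose two ortho hydroxyls are equivalent.

Step 2
Reactants: 2 2,6-dihydroxy-4-methoxybenzaldehyde; 3 ethyl diazoacetate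
Product: 5 ethyl 4-hydroxy-6-methoxy-1-benzofuran-3-carboxylate, via cyclic hemiacetal 4 (not isolated)
Conditions: HBF4·OEt2 (10 mol%), CH2Cl2, rt; then conc. H2SO4, rt
Reagents that add atoms: none
Why: Acid-catalysed addition of the diazo ester to the aldehyde, 1,2-aryl shift with loss of N2, hemiacetal closure by either of the two equivalent hydroxyls and acid dehydration (salicylaldehyde–diazoacetate benzofuran synthesis) should give the 3-carboxylate with the furan CH free and leave one hydroxyl, the future B6 oxygen, in the peri position.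

Step 3
Reactants: 5 ethyl 4-hydroxy-6-methoxy-1-benzofuran-3-carboxylate
Product: 6 ethyl 5-formyl-4-hydroxy-6-methoxy-1-benzofuran-3-carboxylate
Conditions: MgCl2, Et3N, (CH2O)n, MeCN, reflux; aq. HCl
Reagents that add atoms: paraformaldehyde (as formaldehyde), C=O
Why: Magnesium-phenoxide-directed ortho-formylation (Casnati–Skattebøl reaction) delivers formaldehyde only ortho to the free hydroxyl, and the single open ortho position is the future B1 carbon because the other one is the ring-fusion carbon.

Step 4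
Reactants: 6 ethyl 5-formyl-4-hydroxy-6-methoxy-1-benzofuran-3-carboxylate
Product: 7 ethyl 4-(benzyloxy)-5-formyl-6-methoxy-1-benzofuran-3-carboxylate
Conditions: BnBr, K2CO3, DMF, 60 °C
Reagents that add atoms: benzyl bromide, BrCc1ccccc1
Why: Williamson etherification of the only phenol puts the hydrogenolysable benzyl group on the B6 oxygen.

Step 5
Reactants: 7 ethyl 4-(benzyloxy)-5-formyl-6-methoxy-1-benzofuran-3-carboxylate
Product: 9 ethyl 4-(benzyloxy)-5-hydroxy-6-methoxy-1-benzofuran-3-carboxylate, via aryl formate 8 (not isolated)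
Conditions: mCPBA, CH2Cl2, 0 °C to rt; then K2CO3 (cat.), EtOH, rt
Reagents that add atoms: mCPBA, OOC(=O)c1cccc(Cl)c1
Why: Baeyer–Villiger oxidation of an aldehyde flanked by two alkoxy groups (Dakin-type) proceeds by migration of the electron-rich aryl group to the formate, whose mild ethanolysis should unveil the B1 hydroxyl without touching the ethyl ester.

Step 6
Reactants: 9 ethyl 4-(benzyloxy)-5-hydroxy-6-methoxy-1-benzofuran-3-carboxylate
Product: 10 ethyl 4-(benzyloxy)-6-methoxy-5-(methoxymethoxy)-1-benzofuran-3-carboxylate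
Conditions: NaH, DMF, 0 °C; MOMCl, 0 °C to rt
Reagents that add atoms: chloromethyl methyl ether, COCCl
Why: Alkylation of the sodium phenoxide with the small chloromethyl ether (acetal protection) should cope with the doubly flanked hydroxyl and makes B1–OMOM orthogonal to B6–OBn.

Step 7
Reactants: 10 ethyl 4-(benzyloxy)-6-methoxy-5-(methoxymethoxy)-1-benzofuran-3-carboxylate
Product: 11 4-(benzyloxy)-6-methoxy-5-(methoxymethoxy)-1-benzofuran-3-carboxylic acid
Conditions: LiOH·H2O, THF/EtOH/H2O, 50 °C; then aq. HCl to pH 4, 0 °C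
Reagents that add atoms: lithium hydroxide, [Li+].[OH-]
Why: Ester saponification with hydroxide, to which benzyl and MOM ethers are inert, followed by cold acidification to pH 4 that spares the acetal.

Step 8
Reactants: 11 4-(benzyloxy)-6-methoxy-5-(methoxymethoxy)-1-benzofuran-3-carboxylic acid; 12 hexacarbonylchromium Cr(CO)6
Product: 15 pentacarbonyl{[4-(benzyloxy)-6-methoxy-5-(methoxymethoxy)-1-benzofuran-3-yl](methoxy)methylidene}chromium, via acid chloride 13 (not isolated), via sodium acylchromate 14 (not isolated)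
Conditions: (a) 1-chloro-N,N,2-trimethylprop-1-en-1-amine, CH2Cl2, 0 °C to rt, evaporation; (b) Na2Cr(CO)5 [from Cr(CO)6 and sodium naphthalenide, THF, −78 °C], THF, −78 to 0 °C; (c) Me3OBF4, CH2Cl2, 0 °C
Reagents that add atoms: trimethyloxonium tetrafluoroborate, C[O+](C)C.F[B-](F)(F)F
Why: Acylation of the pentacarbonylchromate dianion by the acid chloride and O-methylation of the resulting acylchromate (the acid chloride variant of the Fischer carbene synthesis) should give the methoxycarbene without a 3-lithiobenzofuran, which would ring-open to an alkynylphenoxide, while the neutral chloroenamine makes the acid chloride without HCl so that the MOM acetal survives.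

Step 9
Reactants: 15 pentacarbonyl{[4-(benzyloxy)-6-methoxy-5-(methoxymethoxy)-1-benzofuran-3-yl](methoxy)methylidene}chromium; 16 ethoxyacetylene
Product: 18 9-(benzyloxy)-3-ethoxy-1,7-dimethoxy-8-(methoxymethoxy)dibenzo[b,d]furan-4-ol, via tricarbonylchromium arene complex 17 (not isolated)
Conditions: 16 (3 equiv, ca. 40 wt% in hexanes), THF (0.05 M), 50 °C, Ar; then air, CH2Cl2, rt
Reagents that add atoms: none
Why: Dötz benzannulation: loss of a cis CO lets the alkyne coordinate and insert into the Cr=C bond to give a vinylcarbene, CO insertion gives a vinylketene, and 6π-electrocyclisation of this dienylketene onto the furan CH carbon followed by tautomerisation of the cyclohexadienone gives the phenol as its Cr(CO)3 complex, which air cleaves. The closest known reaction type is the benzannulation of furyl, benzofuryl and indolyl (alkoxy)carbene complexes of zerovalent chromium with terminal alkynes to benzofurans, dibenzofurans and carbazoles. Ring C closes in the electrocyclisation, which makes the C2–C1 bond, after C5–C4 and C3–C2 have been made in the two insertion events. No stereocentre is formed. The step needs regioselective alkyne insertion, and the unsubstituted, nucleophilic terminus of the ynol ether should bond to the electrophilic carbene carbon, which is also the steric preference of terminal alkynes, so that OEt ends at C3 beside the CO-derived C2–OH and H at C4; the fusion itself is fixed because the other neighbour of the carbene-bearing carbon is the quaternary ring-fusion carbon. Phenol formation over cyclopentannulation or furan by-products is favoured by the alkoxy (not amino) carbene and an ether solvent at moderate temperature.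

Step 10
Reactants: 18 9-(benzyloxy)-3-ethoxy-1,7-dimethoxy-8-(methoxymethoxy)dibenzo[b,d]furan-4-ol; 19 1-bromo-3,5-dimethoxybenzene
Product: 20 9-(benzyloxy)-4-(3,5-dimethoxyphenoxy)-3-ethoxy-1,7-dimethoxy-8-(methoxymethoxy)dibenzo[b,d]furan
Conditions: CuI (10 mol%), picolinic acid (20 mol%), K3PO4, DMSO, 90 °C, Ar
Reagents that add atoms: none
Why: Ligand-accelerated Ullmann diaryl ether synthesis with monovalent copper, in which the C2 phenoxide is the only nucleophile and the picolinate system is suited to ortho-disubstituted phenols with unhindered aryl bromides, installs ring F.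

Step 11
Reactants: 20 9-(benzyloxy)-4-(3,5-dimethoxyphenoxy)-3-ethoxy-1,7-dimethoxy-8-(methoxymethoxy)dibenzo[b,d]furan
Product: 21 6-(3,5-dimethoxyphenoxy)-7-ethoxy-3,9-dimethoxy-2-(methoxymethoxy)dibenzo[b,d]furan-1-ol (free B6–OH)
Conditions: H2 (1 atm), 10% Pd/C, EtOAc/EtOH, rt
Reagents that add atoms: none
Why: Hydrogenolysis of the single benzyl ether frees only the B6 hydroxyl, since methyl, ethyl, MOM and diaryl ethers are inert.

Step 12
Reactants: 22 6-chlorovanillin
Product: 23 5,6-dichlorovanillin
Conditions: SO2Cl2, AcOH, rt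
Reagents that add atoms: sulfuryl chloride, O=S(=O)(Cl)Cl
Why: Electrophilic aromatic chlorination at the only position ortho to the phenol hydroxyl, the selectivity by which vanillin itself is chlorinated at its 5-position.

Step 13
Reactants: 23 5,6-dichlorovanillin
Product: 25 2,3-dichloro-5-methoxy-1,4-benzoquinone, via dichlorohydroquinone 24 (not isolated)
Conditions: H2O2 (30%), aq. NaOH, 0 °C to rt, N2; aq. HCl; then FeCl3, H2O/EtOAc, rt
Reagents that add atoms: hydrogen peroxide, OO
Why: Dakin oxidation of the para-hydroxybenzaldehyde (aryl migration in the hydroperoxide adduct, then formate hydrolysis) gives the hydroquinone, which trivalent iron oxidises to the quinone with the substitution pattern fixed by the vanillin skeleton.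

Step 14
Reactants: 21 6-(3,5-dimethoxyphenoxy)-7-ethoxy-3,9-dimethoxy-2-(methoxymethoxy)dibenzo[b,d]furan-1-ol; 25 2,3-dichloro-5-methoxy-1,4-benzoquinone
Product: 26 3-chloro-5-methoxy-2-{[6-(3,5-dimethoxyphenoxy)-7-ethoxy-3,9-dimethoxy-2-(methoxymethoxy)dibenzo[b,d]furan-1-yl]oxy}-1,4-benzoquinone (B6–O–C5′ ether)
Conditions: K2CO3, MeCN, 0 °C to rt, Ar
Reagents that add atoms: none
Why: Addition–elimination of the B6 phenoxide on the chloroquinone should occur at the chlorine-bearing carbon para to the methoxy group (C5′), because the methoxy group deactivates the carbonyl it is conjugated with (C4′) and leaves the C1′ carbonyl as acceptor, as in additions to 2-methoxybenzoquinones, while B1 is still blocked as its MOM ether.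

Step 15
Reactants: 26 B6–O–C5′ aryloxychloroquinone
Product: 28 dibenzodioxin quinone (ring A as 2-methoxy-1,4-quinone with C1′ and C4′ as carbonyls, fused through C6′–O–B1 and C5′–O–B6), via free B1 phenol 27 (not isolated)
Conditions: TFA, CH2Cl2, 0 °C to rt; evaporation; then K2CO3, DMF, rt
Reagents that add atoms: none
Why: Acidolysis of the MOM acetal frees B1–OH, whose phenoxide should close the six-membered dioxin by intramolecular addition–elimination at the remaining chlorine-bearing carbon C6′, as in annulations of catechols with 2,3-dichloroquinones.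

Step 16
Reactants: 28 dibenzodioxin quinone
Product: 30 C4′ isopropyl ether of the dioxin hydroquinone (C1′–OH free), via dioxin hydroquinone 29 (not isolated)
Conditions: Na2S2O4, THF/H2O, rt; extraction under Ar; then 2-bromopropane (1.5 equiv), K2CO3 (1.1 equiv), DMF, 40 °C
Reagents that add atoms: 2-bromopropane, CC(C)Br
Why: Dithionite reduction of the quinone followed by Williamson alkylation with a secondary halide should take the C4′ hydroxyl (one ortho hydrogen, two meta oxygens) in preference to the C1′ hydroxyl flanked by two oxygens, as 2,6-dialkoxyhydroquinones alkylate at their less flanked hydroxyl.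

Step 17
Reactants: 30 C4′ isopropyl ether with free C1′–OH; 19 1-bromo-3,5-dimethoxybenzene
Product: 31 fully alkylated phlorofucofuroeckol A (seven methyl ethers, C3 ethyl ether, C4′ isopropyl ether)
Conditions: CuI (20 mol%), picolinic acid (40 mol%), K3PO4, DMSO, 100 °C, Ar
Reagents that add atoms: none
Why: A second ligand-accelerated Ullmann etherification with monovalent copper installs ring E on C1′–OH, now the only free hydroxyl, using an unhindered aryl bromide.

Step 18
Reactants: 31 fully alkylated phlorofucofuroeckol A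
Product: 32 phlorofucofuroeckol A
Conditions: BBr3 (excess), CH2Cl2, −78 °C to rt; MeOH, then H2O; reversed-phase chromatography under Ar
Reagents that add atoms: none
Why: Boron tribromide ether cleavage should remove all nine alkyl groups by bromide attack on the boron-activated alkyl carbons, whereas the diaryl ether, dibenzofuran and dioxin C–O bonds have no such pathway and stay intact.

**Compound list**

1 | 2-hydroxy-4,6-dimethoxybenzaldehyde | COc1cc(O)c(C=O)c(OC)c1 | starting material
2 | 2,6-dihydroxy-4-methoxybenzaldehyde | COc1cc(O)c(C=O)c(O)c1 | intermediate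
3 | ethyl diazoacetate | CCOC(=O)C=[N+]=[N-] | starting material
4 | ethyl 2,4-dihydroxy-6-methoxy-2,3-dihydro-1-benzofuran-3-carboxylate (cyclic hemiacetal, mixture of racemic diastereomers, not isolated) | CCOC(=O)C1C(O)Oc2cc(OC)cc(O)c12 | intermediate
5 | ethyl 4-hydroxy-6-methoxy-1-benzofuran-3-carboxylate | CCOC(=O)c1coc2cc(OC)cc(O)c12 | intermediate
6 | ethyl 5-formyl-4-hydroxy-6-methoxy-1-benzofuran-3-carboxylate | CCOC(=O)c1coc2cc(OC)c(C=O)c(O)c12 | intermediate
7 | ethyl 4-(benzyloxy)-5-formyl-6-methoxy-1-benzofuran-3-carboxylate | CCOC(=O)c1coc2cc(OC)c(C=O)c(OCc3ccccc3)c12 | intermediate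
8 | ethyl 4-(benzyloxy)-5-(formyloxy)-6-methoxy-1-benzofuran-3-carboxylate (not isolated) | CCOC(=O)c1coc2cc(OC)c(OC=O)c(OCc3ccccc3)c12 | intermediate
9 | ethyl 4-(benzyloxy)-5-hydroxy-6-methoxy-1-benzofuran-3-carboxylate | CCOC(=O)c1coc2cc(OC)c(O)c(OCc3ccccc3)c12 | intermediate
10 | ethyl 4-(benzyloxy)-6-methoxy-5-(methoxymethoxy)-1-benzofuran-3-carboxylate | CCOC(=O)c1coc2cc(OC)c(OCOC)c(OCc3ccccc3)c12 | intermediate
11 | 4-(benzyloxy)-6-methoxy-5-(methoxymethoxy)-1-benzofuran-3-carboxylic acid | OC(=O)c1coc2cc(OC)c(OCOC)c(OCc3ccccc3)c12 | intermediate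
12 | hexacarbonylchromium, Cr(CO)6 | O=C=[Cr](=C=O)(=C=O)(=C=O)(=C=O)=C=O | starting material
13 | 4-(benzyloxy)-6-methoxy-5-(methoxymethoxy)-1-benzofuran-3-carbonyl chloride (not isolated) | ClC(=O)c1coc2cc(OC)c(OCOC)c(OCc3ccccc3)c12 | intermediate
14 | sodium pentacarbonyl{[4-(benzyloxy)-6-methoxy-5-(methoxymethoxy)-1-benzofuran-3-yl]carbonyl}chromate (not isolated) | [Na+].[O-]C(c1coc2cc(OC)c(OCOC)c(OCc3ccccc3)c12)=[Cr](=C=O)(=C=O)(=C=O)(=C=O)=C=O | intermediate
15 | pentacarbonyl{[4-(benzyloxy)-6-methoxy-5-(methoxymethoxy)-1-benzofuran-3-yl](methoxy)methylidene}chromium (zerovalent chromium) | COC(c1coc2cc(OC)c(OCOC)c(OCc3ccccc3)c12)=[Cr](=C=O)(=C=O)(=C=O)(=C=O)=C=O | intermediate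
16 | ethoxyacetylene | CCOC#C | starting material
17 | tricarbonylchromium complex of 18, metal η6-bound to ring C (not isolated; the η6 bond is written as a dot) | COc1cc(OCC)c(O)c2oc3cc(OC)c(OCOC)c(OCc4ccccc4)c3c12.O=C=[Cr](=C=O)=C=O | intermediate
18 | 9-(benzyloxy)-3-ethoxy-1,7-dimethoxy-8-(methoxymethoxy)dibenzo[b,d]furan-4-ol (C2–OH free, C3–OEt, C5–OMe, B2–OMe, B1–OMOM, B6–OBn) | COc1cc(OCC)c(O)c2oc3cc(OC)c(OCOC)c(OCc4ccccc4)c3c12 | intermediate
19 | 1-bromo-3,5-dimethoxybenzene | COc1cc(Br)cc(OC)c1 | starting material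
20 | 9-(benzyloxy)-4-(3,5-dimethoxyphenoxy)-3-ethoxy-1,7-dimethoxy-8-(methoxymethoxy)dibenzo[b,d]furan | COc1cc(OCC)c(Oc2cc(OC)cc(OC)c2)c2oc3cc(OC)c(OCOC)c(OCc4ccccc4)c3c12 | intermediate
21 | 6-(3,5-dimethoxyphenoxy)-7-ethoxy-3,9-dimethoxy-2-(methoxymethoxy)dibenzo[b,d]furan-1-ol | COc1cc(OCC)c(Oc2cc(OC)cc(OC)c2)c2oc3cc(OC)c(OCOC)c(O)c3c12 | intermediate
22 | 6-chlorovanillin (2-chloro-4-hydroxy-5-methoxybenzaldehyde) | COc1cc(C=O)c(Cl)cc1O | starting material
23 | 5,6-dichlorovanillin (2,3-dichloro-4-hydroxy-5-methoxybenzaldehyde) | COc1cc(C=O)c(Cl)c(Cl)c1O | intermediate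
24 | 2,3-dichloro-5-methoxybenzene-1,4-diol (not isolated) | COc1cc(O)c(Cl)c(Cl)c1O | intermediate
25 | 2,3-dichloro-5-methoxy-1,4-benzoquinone | COC1=CC(=O)C(Cl)=C(Cl)C1=O | intermediate
26 | 3-chloro-5-methoxy-2-{[6-(3,5-dimethoxyphenoxy)-7-ethoxy-3,9-dimethoxy-2-(methoxymethoxy)dibenzo[b,d]furan-1-yl]oxy}-1,4-benzoquinone | COc1cc(OCC)c(Oc2cc(OC)cc(OC)c2)c2oc3cc(OC)c(OCOC)c(OC4=C(Cl)C(=O)C(OC)=CC4=O)c3c12 | intermediate
27 | 26 with free B1–OH in place of B1–OMOM (not isolated) | COc1cc(OCC)c(Oc2cc(OC)cc(OC)c2)c2oc3cc(OC)c(O)c(OC4=C(Cl)C(=O)C(OC)=CC4=O)c3c12 | intermediate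
28 | dibenzodioxin quinone: rings F, C, B as in 21, ring A a 2-methoxy-1,4-quinone (C1′ and C4′ carbonyls, C2′–OMe, C3′–H) fused through C6′–O–B1 and C5′–O–B6 | COc1cc(OCC)c(Oc2cc(OC)cc(OC)c2)c2oc3cc(OC)c4OC5=C(Oc4c3c12)C(=O)C=C(OC)C5=O | intermediate
29 | dioxin hydroquinone: 28 with C1′–OH and C4′–OH (not isolated) | COc1cc(OCC)c(Oc2cc(OC)cc(OC)c2)c2oc3cc(OC)c4Oc5c(O)c(OC)cc(O)c5Oc4c3c12 | intermediate
30 | 29 with C4′–O-isopropyl and free C1′–OH | COc1cc(OCC)c(Oc2cc(OC)cc(OC)c2)c2oc3cc(OC)c4Oc5c(O)c(OC)cc(OC(C)C)c5Oc4c3c12 | intermediate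
31 | fully alkylated phlorofucofuroeckol A (OMe on rings E and F, C5, B2 and C2′; OEt on C3; O-isopropyl on C4′) | COc1cc(OCC)c(Oc2cc(OC)cc(OC)c2)c2oc3cc(OC)c4Oc5c(Oc6cc(OC)cc(OC)c6)c(OC)cc(OC(C)C)c5Oc4c3c12 | intermediate
32 | phlorofucofuroeckol A | Oc1cc(O)cc(Oc2c(O)cc(O)c3c2Oc2c(O)cc4oc5c(Oc6cc(O)cc(O)c6)c(O)cc(O)c5c4c2O3)c1 | target

**Step count**

Total step count: 18 (16 on the main line, 2 for quinone 25).
Longest linear sequence: 16 steps (steps 1–11 and 14–18, from 1 to 32).

**Three steps most likely to fail**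

1. Step 9. The ynol ether may insert without the following CO insertion and electrocyclisation, oligomerise at the metal, or insert with the reverse orientation, so that little of the phenol forms. The fallback sets out from 15 and moves the C3 oxygen into a separate oxidation. Benzannulation of 15 with 3,3-diethoxyprop-1-yne, an ordinary terminal alkyne that places its substituent beside the new hydroxyl by the usual steric rule, should give 9-(benzyloxy)-3-(diethoxymethyl)-1,7-dimethoxy-8-(methoxymethoxy)dibenzo[b,d]furan-4-ol F1. Ullmann coupling with 19 (CuI, picolinic acid, K3PO4, DMSO) gives the ring F ether F2. Acetal hydrolysis (PPTS, acetone/H2O) gives the C3 aldehyde F3. Baeyer–Villiger oxidation (mCPBA, NaHCO3, CH2Cl2) gives the C3 formate F4, and methanolysis (K2CO3, MeOH) gives the C3 phenol F5. Ethylation (EtI, K2CO3, DMF) brings the material back to the route at 20.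

2. Step 16. The alkylation may not discriminate cleanly between the two hydroquinone hydroxyls, or the hydroquinone may reoxidise before it is trapped. The fallback sets out from 28, which is reduced to 29 as before. Silylation with TIPSCl and imidazole (DMF, 0 °C), far more sensitive to flanking groups than alkylation, should give the C4′ triisopropylsilyl ether F9. Chan–Lam coupling of its C1′–OH with (3,5-dimethoxyphenyl)boronic acid (Cu(OAc)2, pyridine, 4 Å sieves, CH2Cl2, air, rt) tolerates the silyl ether and gives the ring E ether F10. TBAF/AcOH gives the C4′ phenol F11. BBr3 as in step 18 brings the material back to the route at 32.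

3. Step 14. The phenoxide may attack both chlorine-bearing carbons of the quinone, or be oxidised by it through electron transfer, which would erode orientation and yield. The fallback sets out from 21 and uses a quinone with a single leaving group. Oxidative demethylation of 1-bromo-2,4,5-trimethoxybenzene with (NH4)2Ce(NO3)6 (MeCN/H2O) gives 2-bromo-5-methoxy-1,4-benzoquinone F6. Its bromine-bearing carbon is the C5′ position, so substitution by 21 (K2CO3, MeCN) can only give the B6–O–C5′ aryloxyquinone F7. TFA removes the MOM group to give the free B1 phenol F8. K2CO3 in DMF under air should then close the dioxin by intramolecular oxa-Michael addition at C6′ and reoxidise the resulting hydroquinone 29, which brings the material back to the route at 28.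

**Further compounds**

F1 | step 9 | 9-(benzyloxy)-3-(diethoxymethyl)-1,7-dimethoxy-8-(methoxymethoxy)dibenzo[b,d]furan-4-ol | COc1cc(C(OCC)OCC)c(O)c2oc3cc(OC)c(OCOC)c(OCc4ccccc4)c3c12
F2 | step 9 | 9-(benzyloxy)-3-(diethoxymethyl)-4-(3,5-dimethoxyphenoxy)-1,7-dimethoxy-8-(methoxymethoxy)dibenzo[b,d]furan | COc1cc(C(OCC)OCC)c(Oc2cc(OC)cc(OC)c2)c2oc3cc(OC)c(OCOC)c(OCc4ccccc4)c3c12
F3 | step 9 | 9-(benzyloxy)-4-(3,5-dimethoxyphenoxy)-1,7-dimethoxy-8-(methoxymethoxy)dibenzo[b,d]furan-3-carbaldehyde | COc1cc(C=O)c(Oc2cc(OC)cc(OC)c2)c2oc3cc(OC)c(OCOC)c(OCc4ccccc4)c3c12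
F4 | step 9 | 9-(benzyloxy)-4-(3,5-dimethoxyphenoxy)-1,7-dimethoxy-8-(methoxymethoxy)dibenzo[b,d]furan-3-yl formate | COc1cc(OC=O)c(Oc2cc(OC)cc(OC)c2)c2oc3cc(OC)c(OCOC)c(OCc4ccccc4)c3c12
F5 | step 9 | 9-(benzyloxy)-4-(3,5-dimethoxyphenoxy)-1,7-dimethoxy-8-(methoxymethoxy)dibenzo[b,d]furan-3-ol | COc1cc(O)c(Oc2cc(OC)cc(OC)c2)c2oc3cc(OC)c(OCOC)c(OCc4ccccc4)c3c12
F6 | step 14 | 2-bromo-5-methoxy-1,4-benzoquinone | COC1=CC(=O)C(Br)=CC1=O
F7 | step 14 | 5-methoxy-2-{[6-(3,5-dimethoxyphenoxy)-7-ethoxy-3,9-dimethoxy-2-(methoxymethoxy)dibenzo[b,d]furan-1-yl]oxy}-1,4-benzoquinone | COc1cc(OCC)c(Oc2cc(OC)cc(OC)c2)c2oc3cc(OC)c(OCOC)c(OC4=CC(=O)C(OC)=CC4=O)c3c12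
F8 | step 14 | F7 with free B1–OH in place of B1–OMOM | COc1cc(OCC)c(Oc2cc(OC)cc(OC)c2)c2oc3cc(OC)c(O)c(OC4=CC(=O)C(OC)=CC4=O)c3c12
F9 | step 16 | 29 with C4′–O-triisopropylsilyl and free C1′–OH | COc1cc(OCC)c(Oc2cc(OC)cc(OC)c2)c2oc3cc(OC)c4Oc5c(O)c(OC)cc(O[Si](C(C)C)(C(C)C)C(C)C)c5Oc4c3c12
F10 | step 16 | F9 with C1′–O-(3,5-dimethoxyphenyl) | COc1cc(OCC)c(Oc2cc(OC)cc(OC)c2)c2oc3cc(OC)c4Oc5c(Oc6cc(OC)cc(OC)c6)c(OC)cc(O[Si](C(C)C)(C(C)C)C(C)C)c5Oc4c3c12
F11 | step 16 | F10 with free C4′–OH | COc1cc(OCC)c(Oc2cc(OC)cc(OC)c2)c2oc3cc(OC)c4Oc5c(Oc6cc(OC)cc(OC)c6)c(OC)cc(O)c5Oc4c3c12
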